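You must pick one set-up for this charge, so you want a number that says how long target can sit in a flask.

| flask | starting material | reagent | remark | time |
|---|---|---|---|---|
| dawn | 0.10 M | 0.070 M | run made earlier |  |
| winter | 0.10 M | 0.035 M | run made earlier |  |
| spring | 0.10 M | 0.14 M | run made earlier |  |
| green | 0.10 M (fed, over 2.00 h) | 0.0700 M | a stirred flask in which starting material is dosed at a steady rate over 2.00 h without added volume, worked up at 2.0 h | 2.0 h |
| teal | 0.10 M | 0.0700 M | one stirred flow tank at steady state, fed with the mixture as stated, mean residence time 10.0 h |  |
| red | 0.10 M | 0.0700 M | a single well-mixed tank run continuously and read at steady state, 2.0 h in it on average |  |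
| ochre | 0.10 M | 0.0700 M | everything together in a closed stirred flask, run for 2.0 h | 2.0 h |

| run | time / min | target / % | isomer of the product A / % |
|---|---|---|---|
| dawn | 6.00 | 2 | 0 |
| dawn | 10.0 | 8 | 0 |
| dawn | 20.0 | 10 | 0 |
| dawn | 40.0 | 19 | 3 |
| dawn | 80.0 | 30 | 0 |
| winter | 6.00 | 3 | 1 |
| winter | 20.0 | 7 | 3 |
| winter | 30.0 | 8 | 0 |
| winter | 50.0 | 14 | 2 |
| winter | 80.0 | 15 | 0 |
| spring | 15.0 | 20 | 0 |
| spring | 30.0 | 28 | 1 |
| spring | 40.0 | 37 | 4 |
| spring | 60.0 | 45 | 3 |
| spring | 80.0 | 49 | 0 |

(standard deviation of a reading: 2 percentage points)

- percentages count the starting material that a species holds: one side product counts as two
- the stated concentrations are those of everything mixed, before any reaction; amounts are the same in each set-up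
- candidate steps: starting material <-> other conformer; target <-> isomer of the product B; starting material + reagent -> target; starting material + target -> side product; reagent + other conformer -> isomer of the product A
- the feed brings no volume worth counting
- the earlier runs were made in a closed, stirred flask

- the set-up with the highest share of target in all that became target or isomer of the product A or side product or isomer of the product B, at the outlet or at the end ("none" if the first two lie within 2 percentage points) (green / teal / red / ochre / none)
- share of target in all that became target or isomer of the product A or side product or isomer of the product B, at the outlet or at the end, green
- share of target in all that became target or isomer of the product A or side product or isomer of the product B, at the outlet or at the end, teal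
- share of target in all that became target or isomer of the product A or side product or isomer of the product B, at the outlet or at the end, red
- share of target in all that became target or isomer of the product A or side product or isomer of the product B, at the outlet or at the end, ochre

The spring run looks clean and yet does not add up. Its first reading, 20% of target at 15.0 min with c(reagent) at 0.14 M, gives a pace of 0.0952 M⁻¹ min⁻¹ for starting material + reagent → target. Carried forward as a plain second-order reaction, that pace gives 55.5% at 80.0 min, but the flask reads 49%, and isomer of the product A reads 0% there. So 6.5 percentage points are missing, more than the scatter of 2 points, with nothing read to hold them.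

I book this gap to a slow loss of target into species that are not read. Taking the mid-run reading of 37% as the mean held over the 80.0 min, I get the leak time, the mean life of target against all its losses taken together as pseudo-first-order, of 7.59 h, a reading that carries the scatter of its few points.

The share of target is then the leak time divided by the leak time plus the mean age of the product, leaving isomer of the product A out. The mean age is 10.0 h in teal and 2.0 h in red, both on average. In ochre target forms early, for the dawn run, with ochre's charge, gains 19% in its first 40.0 min, more than the 11 points of the following 40.0 min, so I take 1.33 h, and in green, where target forms mostly late from the dosed material, 0.667 h. So I reckon green 91.9%, ochre 85.1%, red 79.2% and teal 43.2%, with green ahead of the others.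

The forecast gives green 81%, ochre 72%, red 67% and teal 40%, of which it says “long exposure, about 40%, very uncertain”, and it chooses green.

The simulation gives green 86.8%, ochre 79.6%, red 73.1% and teal 41.4%, so green is best.

    starting material ⇌ other conformer (K = 0.540, k = 0.00350 min⁻¹)
    target ⇌ isomer of the product B (K = 5.20, k = 0.00230 min⁻¹)
    starting material + reagent → target (k = 0.110 M⁻¹ min⁻¹)
    starting material + target → side product (k = 0.00450 M⁻¹ min⁻¹)
    reagent + other conformer → isomer of the product A (k = 0.0170 M⁻¹ min⁻¹)

Teal's mean stay is 1.32 leak times, longer than the leak time itself, and its share of 41.4% sits close to my 43.2%. With the conversion of target into isomer of the product B taken away, both ways, teal trails green by 16 points instead of 45 points, so that step is the largest single effect in the difference between these two flasks. Red, the second tank, stays 0.264 leak times on average, and the same rule gives 79.2% against its simulated 73.1%.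

The runs were computed for substances that don't exist, and the scatter is random.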